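Follow one substrate molecule. You have a closed, stirred flask of substrate under a gas phase held at a fixed saturation level, and one earlier run, north, at twice this flask's charge.

- north: substrate 56 mM; gas phase 5 mM (held); run made earlier
- flask: substrate 28 mM; gas phase 5.0 mM (held); time 8.0 d

- north (time / d: target / %, substrate / %): 0.333: 11.3, 21.5; 0.625: 9.1, 8.2; 1.04: 4.7, 3.8; 1.25: 2.3, 1.9; 1.67: 0.1, 1.4; 2.08: 0.5, 0.7; 2.50: 0.1, 0.5

(readings scatter by 0.5 percentage points)

- what was read earlier has a scatter of 0.5 percentage points, one standard deviation
- at the start none of the gas phase is in solution
- a reading or a percentage of target counts all its forms, free or not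
- a reading of substrate is of its free form alone

- time, not beyond 8.0 d, at which the flask holds most target
- the amount of target, in percent of the substrate charged, at that time
- the first time at which target reaches 8.5%, in the same percent, in d

At north's first reading, 0.333 d, free substrate is down to 21.5% of its charge, yet target stands at just 11.3%. If substrate simply became target, target would stand near 78.5%. They fit if each molecule meets a fork. Target standing per substrate gone is 14.4%, a reading with its scatter; call this the fork share, the field's selectivity.

My own reckoning assumes that this share and north's early decay rate, 4.62 d⁻¹, both hold at the same gas level and half the charge. Reaching 8.5% then needs 59.0% of the substrate gone, which takes 0.193 d.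

The forecast expects 10% at 0.42 d and 8.5% at 0.22 d, which is later than my time. It leans on one branch of its reasoning: "If it scales with charge, the peak stays near 11%".

This flask gives 12.2% at 0.346 d and reaches 8.5% at 0.166 d.

    gas phase ⇌ dissolved gas, rate k1*(csat - [dissolved gas]) (kL = 1.10 × 10⁻⁴ s⁻¹)
    substrate + dissolved gas ⇌ target (K = 180 M⁻¹, k = 0.00600 M⁻¹ s⁻¹)
    substrate → side product (k = 3.80 × 10⁻⁵ s⁻¹)
    target ⇌ isomer of the product (K = 29.0, k = 4.40 × 10⁻⁵ s⁻¹)
    substrate + target ⇌ idle adduct, settled at all times (K = 170 M⁻¹)

At 0.346 d this flask has 79.2% of its substrate gone, counted as in north, so the carried share gives 11.4% target, and the flask holds 12.2%. At 0.191 d, the step to side product uses substrate 2.3 times as fast as the forward step to target.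

In a neighbour flask with 11 mM of substrate, the carried share, assumed to hold again and applied to the whole charge, gives an estimate of 14.4% target. The computed highest amount in that neighbour flask is 12.2%, lower than that estimate.

The earlier runs and the new flask were generated by integration on assumed constants.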